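**Retrosynthetic overview**
1. The target is a hetero-dimer of two 10-hydroxyguaianolides joined through a norbornane (bonds C2–C2′ and C3–C5′). Its cyclopentene ring A (C1–C5) holds the only isolated tetrasubstituted alkene, C4=C5, and both alkene carbons hang cis and endo from neighbouring norbornane carbons (C4 on C3, C5 through C1 on C2). Ring A is therefore closed last, by ring-closing metathesis of a 1,6-diene (C4 isopropenyl, C5 methylene).
2. The diene comes from the 1,5-diketone (C4 methyl ketone, C5 ring ketone) by double methylenation. The diketone is the endo Diels–Alder adduct (norbornane) of the 2-silyloxycyclopentadiene of the primed unit and a (Z)-enone in which ring A has been opened at C4=C5 by ozone; the two stored carbonyl groups activate and polarise the dienophile and favour the cross-dimer.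
3. Diene and dienophile both derive from 10-epi-isophotosantonic lactone, made from (−)-α-santonin by the dienone photorearrangement and inversion of C10 (dehydration, then radical hydration).
4. Order of ring formation: γ-lactone, seven-membered ring and cyclopentenone of each half (step 1), norbornane (step 8), ring A (step 10).

Key step: step 10

Remark: guaiane numbering is used, C1–C15 for the unit that contains ring A and C1′–C15′ for the 3′-oxo unit; commercial α-santonin is taken as the natural (−)-enantiomer, whose C6, C7 and C11 centres match both halves of the target.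

Step 1
Reactants: 1 (−)-α-santonin
Product: 2 isophotosantonic lactone
Conditions: hν (medium-pressure Hg lamp, quartz), AcOH/H2O 1:1, reflux
Reagents that add atoms: water, O
Why: Photorearrangement of the cross-conjugated cyclohexadienone: the excited dienone bonds C1 to C5 through a cyclopropyl zwitterion and water opens the C5–C10 bond with inversion at C10, which sets C1 as required and C10 with the hydroxyl cis to H-1 (opposite to the target).

Step 2
Reactants: 2 isophotosantonic lactone
Product: 3 3-oxoguaia-4,10(14)-dien-12,6-olide
Conditions: SOCl2, pyridine, CH2Cl2, −20 → 0 °C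
Reagents that add atoms: none
Why: E2 dehydration through the chlorosulfite can only use the anti hydrogens on C14 and C9 (H-1 is syn to the leaving group), so the exocyclic alkene should predominate, C1 is untouched, and any 9(10)-isomer would converge in step 3.

Step 3
Reactants: 3 3-oxoguaia-4,10(14)-dien-12,6-olide
Product: 4 10-epi-isophotosantonic lactone
Conditions: Co(acac)2 (20 mol %), PhSiH3, O2 (1 atm), THF, 23 °C
Reagents that add atoms: dioxygen, O=O
Why: Mukaiyama hydration (hydrogen atom transfer from a cobalt hydride to C14, capture of the tertiary C10 radical by O2, reduction of the peroxide by the silane); O2 should add axially, anti to the axial C1–H, leaving the C14 methyl equatorial and the hydroxyl trans to H-1 as in the target, while the electron-poor tetrasubstituted enone does not react.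

Step 4
Reactants: 4 10-epi-isophotosantonic lactone
Product: 5 3,10-bis(triethylsilyloxy)guaia-2,4-dien-12,6-olide
Conditions: TESOTf (3 equiv), Et3N, CH2Cl2, −78 → 0 °C
Reagents that add atoms: triethylsilyl trifluoromethanesulfonate, CC[Si](CC)(CC)OS(=O)(=O)C(F)(F)F
Why: Soft enolisation with silyl triflate and amine removes the accessible C2 proton to give the cross-conjugated 2-silyloxy diene and silylates the tertiary alcohol in the same operation, with no stereocenter touched.

Step 5
Reactants: 5 3,10-bis(triethylsilyloxy)guaia-2,4-dien-12,6-olide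
Product: 7 dienyl triflate, via cesium dienolate 6 (not isolated)
Conditions: CsF (1.1 equiv), PhNTf2, DME, 23 °C
Reagents that add atoms: N-phenylbis(trifluoromethanesulfonimide), O=S(=O)(N(c1ccccc1)S(=O)(=O)C(F)(F)F)C(F)(F)F
Why: Fluoride cleaves only the labile silyl enol ether and the regiodefined dienolate is O-sulfonylated by PhNTf2 before it can equilibrate (enolate triflation), no stereocenter being formed.

Step 6
Reactants: 7 dienyl triflate
Product: 8 triflyloxy enedione (4,5-seco)
Conditions: O3, pyridine, CH2Cl2, −78 °C
Reagents that add atoms: ozone, [O-][O+]=O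
Why: Ozonolysis should occur at the electron-rich tetrasubstituted C4=C5 bond and not at the triflate-deactivated C2=C3 bond, opening ring A to the C5 ketone and the C4 methyl ketone with the C2=C3 geometry kept (C1 and acetyl cis), pyridine converting the carbonyl oxide into the ketone in situ.

Step 7
Reactants: 8 triflyloxy enedione (4,5-seco)
Product: 9 (Z)-enedione
Conditions: Pd(OAc)2 (5 mol %), PPh3, HCO2H, Bu3N, DMF, 40 °C
Reagents that add atoms: none
Why: Palladium-catalysed formate reduction of an enol triflate (oxidative addition to zerovalent palladium, formate exchange, loss of CO2, C–H reductive elimination) proceeds with retention and should give the (Z)-enone without touching C1.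

Step 8
Reactants: 5 3,10-bis(triethylsilyloxy)guaia-2,4-dien-12,6-olide; 9 (Z)-enedione
Product: 10 Diels–Alder adduct (diketone)
Conditions: equimolar amounts, toluene (2 M), 40 °C, dark
Reagents that add atoms: none
Why: Intermolecular Diels–Alder reaction of an electron-rich 2-silyloxy diene with an enone, in which the two partners combine atom for atom: the silyloxy group directs C2′ to the β-carbon C2 and C5′ to the α-carbon C3; the dienophile adds to the diene face anti to C10′ (sets C2′ and C5′); the acetyl group and its cis partner C1 go endo (sets C2 and C3); and the alkene should react on its H-1 face in the rotamer that keeps the C5 carbonyl in the alkene plane, as in the closed ring.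

Step 9
Reactants: 10 Diels–Alder adduct (diketone)
Product: 11 bis-methylene diene
Conditions: Cp2Ti(μ-CH2)(μ-Cl)AlMe2 (3 equiv), pyridine, THF/toluene, −40 → 0 °C
Reagents that add atoms: Tebbe reagent, C[Al-]1(C)C[Ti](C2C=CC=C2)(C2C=CC=C2)[Cl+]1
Why: Tebbe methylenation converts both ketones, including the hindered C5 ketone, into 1,1-disubstituted alkenes under non-basic conditions at a temperature at which lactones and the silyl enol ether do not react, so C1 and C3 are not epimerised.

Step 10
Reactants: 11 bis-methylene diene
Product: 12 tris(triethylsilyl) derivative of the target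
Conditions: RuCl2(1,3-di-o-tolylimidazolidin-2-ylidene)(=CH-C6H4-2-OiPr) (10 mol %), 2,6-dichloro-1,4-benzoquinone, toluene, 100 °C, Ar sparge
Reagents that add atoms: none
Why: Ring-closing olefin metathesis: a ruthenium methylidene exchanges with one 1,1-disubstituted alkene, the resulting disubstituted alkylidene adds to the other alkene in an intramolecular [2+2] step, and cycloreversion of the ruthenacyclobutane releases ethylene and the C4=C5 double bond. The closest known reaction type is the ruthenium-catalysed closure of 2,2′-disubstituted 1,6-dienes to tetrasubstituted cyclopentenes with phosphine-free catalysts that carry small N-aryl carbene ligands. One ring is closed, ring A (C1–C5), by joining the alkene carbons C4 and C5 of the 1,6-diene into an endocyclic double bond, and loss of ethylene makes the closure irreversible. No stereocenter is formed: C1, C2 and C3 are set beforehand, and their cis-endo arrangement on the norbornane holds the isopropenyl group on C3 and the C5 methylene within bonding distance. The step needs chemoselectivity among three alkenes, which the substrate should secure because the third is a tetrasubstituted silyl enol ether inside the norbornene and cannot enter a metallacycle. The competing path is migration of the exocyclic alkenes before closure, which the quinone additive holds back by destroying ruthenium hydrides.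

Step 11
Reactants: 12 tris(triethylsilyl) derivative of the target
Product: 13 CNP0243924.4
Conditions: HF·pyridine, pyridine, THF, 0 → 23 °C
Reagents that add atoms: none
Why: Fluoride-mediated desilylation frees both tertiary alcohols and the 3′-enol, which should be protonated at C4′ on the exo face (the endo face is covered by ring A), placing the C15′ methyl endo as in the target; the buffered medium avoids epimerisation.

**Compound list**
1 | (−)-α-santonin | C[C@H]1[C@@H]2CC[C@]3(C=CC(=O)C(=C3[C@H]2OC1=O)C)C | starting material
2 | isophotosantonic lactone (10-hydroxy-3-oxoguai-4-en-12,6-olide, 10-OH cis to H-1, 10R) | CC1=C2[C@H]3OC(=O)[C@@H](C)[C@@H]3CC[C@@](C)(O)[C@@H]2CC1=O | intermediate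
3 | 3-oxoguaia-4,10(14)-dien-12,6-olide (exocyclic methylene at C10) | CC1=C2[C@H]3OC(=O)[C@@H](C)[C@@H]3CCC(=C)[C@@H]2CC1=O | intermediate
4 | 10-epi-isophotosantonic lactone (10-OH trans to H-1, 10S) | CC1=C2[C@H]3OC(=O)[C@@H](C)[C@@H]3CC[C@](C)(O)[C@@H]2CC1=O | intermediate
5 | 3,10-bis(triethylsilyloxy)guaia-2,4-dien-12,6-olide (2-silyloxy diene) | CC1=C2[C@H]3OC(=O)[C@@H](C)[C@@H]3CC[C@](C)(O[Si](CC)(CC)CC)[C@@H]2C=C1O[Si](CC)(CC)CC | intermediate
6 | cesium dienolate (cesium 10-triethylsilyloxy-12,6-olidoguaia-2,4-dien-3-olate) | CC1=C2[C@H]3OC(=O)[C@@H](C)[C@@H]3CC[C@](C)(O[Si](CC)(CC)CC)[C@@H]2C=C1[O-].[Cs+] | intermediate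
7 | dienyl triflate (10-triethylsilyloxy-3-trifluoromethylsulfonyloxyguaia-2,4-dien-12,6-olide) | CC1=C2[C@H]3OC(=O)[C@@H](C)[C@@H]3CC[C@](C)(O[Si](CC)(CC)CC)[C@@H]2C=C1OS(=O)(=O)C(F)(F)F | intermediate
8 | triflyloxy enedione (4,5-seco-4,5-dioxo-10-triethylsilyloxy-3-trifluoromethylsulfonyloxyguai-2-en-12,6-olide, C1 and acetyl cis on C2=C3) | CC(=O)/C(OS(=O)(=O)C(F)(F)F)=C\[C@@H]1C(=O)[C@H]2OC(=O)[C@@H](C)[C@@H]2CC[C@]1(C)O[Si](CC)(CC)CC | intermediate
9 | (Z)-enedione (4,5-seco-4,5-dioxo-10-triethylsilyloxyguai-2-en-12,6-olide) | CC(=O)/C=C\[C@@H]1C(=O)[C@H]2OC(=O)[C@@H](C)[C@@H]2CC[C@]1(C)O[Si](CC)(CC)CC | intermediate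
10 | Diels–Alder adduct (C2–C2′ and C3–C5′ bonds; endo C1 and endo acetyl; C5 ketone; 3′-silyl enol ether; 10- and 10′-OTES) | O=C1[C@H]2OC(=O)[C@@H](C)[C@@H]2CC[C@](C)(O[Si](CC)(CC)CC)[C@@H]1[C@H]1[C@H]2C(O[Si](CC)(CC)CC)=C(C)[C@]3([C@@H]2[C@@](C)(O[Si](CC)(CC)CC)CC[C@H]2[C@H](C)C(=O)O[C@@H]23)[C@H]1C(C)=O | intermediate
11 | bis-methylene diene (C4 isopropenyl on C3, C5 methylene) | C=C1[C@H]2OC(=O)[C@@H](C)[C@@H]2CC[C@](C)(O[Si](CC)(CC)CC)[C@@H]1[C@H]1[C@H]2C(O[Si](CC)(CC)CC)=C(C)[C@]3([C@@H]2[C@@](C)(O[Si](CC)(CC)CC)CC[C@H]2[C@H](C)C(=O)O[C@@H]23)[C@H]1C(C)=C | intermediate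
12 | tris(triethylsilyl) derivative of the target (10-O, 10′-O and 3′-enol ether) | CC1=C2[C@H]3OC(=O)[C@@H](C)[C@@H]3CC[C@](C)(O[Si](CC)(CC)CC)[C@@H]2[C@H]2[C@H]3C(O[Si](CC)(CC)CC)=C(C)[C@]4([C@@H]3[C@@](C)(O[Si](CC)(CC)CC)CC[C@H]3[C@H](C)C(=O)O[C@@H]34)[C@@H]12 | intermediate
13 | CNP0243924.4 | CC1=C2[C@H]3OC(=O)[C@@H](C)[C@@H]3CC[C@](C)(O)[C@@H]2[C@H]2[C@H]3C(=O)[C@@H](C)[C@]4([C@@H]3[C@@](C)(O)CC[C@H]3[C@H](C)C(=O)O[C@@H]34)[C@@H]12 | target

Total step count: 11. Longest linear sequence: 11 steps (1 → 13 through 9).

**Steps most likely to fail**

Step 8. The dienophile may show poor facial and endo/exo selectivity, because the open-chain (Z)-enone need not react through the ring-like rotamer, and it may isomerise before cycloaddition. Fallback: the configuration of C2 and C3 is taken out of the cycloaddition. Setting out from 5 and triflate 8, used as an alkynone equivalent, the Diels–Alder reaction (toluene, 2,6-di-tert-butyl-4-methylpyridine, 60 °C) should give the tertiary α-keto triflate adduct F1. This loses triflic acid across C2–C3 in the same flask to give the norbornadienyl methyl ketone F2. Conjugate reduction with [(Ph3P)CuH]6 (benzene, t-BuOH, 23 °C) then adds hydride to C2 and a proton to C3, both from the exo face, and comes back to the route at 10.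

Step 10. The two hindered 1,1-disubstituted alkenes may fail to enter the catalytic cycle or may migrate. Fallback: reductive carbonyl coupling instead of metathesis. Setting out from diketone 10, a McMurry reaction (TiCl3(DME)1.5, Zn–Cu couple, DME, slow addition at reflux) joins C4 and C5 directly and comes back to the route at 12; no new compound is made (entry F0). Its own hazard is reductive cleavage of the C6–O bond next to the C5 ketone by low-valent titanium.

Step 3. Oxygen capture at the C10 radical may be poorly face-selective, or the enone may be reduced in competition. Fallback: the methyl group, not the oxygen, is added last. Setting out from 3, ozonolysis of the exocyclic alkene (O3, pyridine, CH2Cl2, −78 °C; the electron-poor enone should survive) gives the 14-nor-10-ketone F3. MeTi(OiPr)3 (THF, −20 °C), which should discriminate the saturated ketone from the enone and the lactone and attack from the equatorial side, then comes back to the route at 4.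

Further compounds
F1 | step 8 | tertiary α-keto triflate adduct | O=C1[C@H]2OC(=O)[C@@H](C)[C@@H]2CC[C@](C)(O[Si](CC)(CC)CC)[C@@H]1[C@H]1[C@H]2C(O[Si](CC)(CC)CC)=C(C)[C@]3([C@@H]2[C@@](C)(O[Si](CC)(CC)CC)CC[C@H]2[C@H](C)C(=O)O[C@@H]23)[C@@]1(OS(=O)(=O)C(F)(F)F)C(C)=O
F2 | step 8 | norbornadienyl methyl ketone | O=C1[C@H]2OC(=O)[C@@H](C)[C@@H]2CC[C@](C)(O[Si](CC)(CC)CC)[C@@H]1C=1[C@H]2C(O[Si](CC)(CC)CC)=C(C)[C@]3([C@@H]2[C@@](C)(O[Si](CC)(CC)CC)CC[C@H]2[C@H](C)C(=O)O[C@@H]23)C1C(C)=O
F0 | step 10 | none | none
F3 | step 3 | 14-nor-10-ketone (3,10-dioxo-14-norguai-4-en-12,6-olide) | CC1=C2[C@H]3OC(=O)[C@@H](C)[C@@H]3CCC(=O)[C@@H]2CC1=O
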